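## Retrosynthetic overview

1. Numbering (eudesmane type): ring A = C1–C2–C3–C4–C5–C10, ring B = C5–C6–C7–C8–C9–C10, C14 = methyl on C10, C15 = exocyclic carbon on C4, C11/C12 = first side-chain carbons; β = face of the C10 methyl.
2. Side chain last: C12–C13 by Suzuki coupling of an (E)-alkenyl iodide with a dienylboronate; the iodide comes from a C7 alkyne by methylalumination, the alkyne from the carvone isopropenyl group via a methyl ketone.
3. Ring A functions: C5–OH/C4=C15 from a singlet-oxygen ene reaction of a C4=C5 alkene; equatorial C1–Br from H-atom-transfer hydrogenation of a C1=C2 alkenyl bromide, made from a C1 ketone, made from a traceless C1 formyl group.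
4. Enabling feature: the allylic alcohol C5(OH)–C4(=C15H2) is an ene-transposed C4=C5 alkene, so ring A is a cyclohexene with its double bond between C3 and C10 (Diels–Alder retron); the C3=C4–C5=C10 diene and acrolein form C2–C3, C1–C10 and the quaternary C10 in one step.
5. Ring order: ring B comes from (R)-carvone (fixes C7); ring A is closed by the cycloaddition on a diene made in two steps.

Key step: step 3

Assumption: the (S)-configured catalyst is written in step 3 on the basis of the usual enal-binding model of this catalyst class; if that model places the new C1–C10 bond on the β face, the enantiomeric catalyst is used with everything else unchanged.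

## Route

Step 1
Reactants: 1 (R)-(−)-carvone
Product: 3 (5R)-2-methyl-5-(prop-1-en-2-yl)cyclohex-1-en-1-yl trifluoromethanesulfonate, via lithium enolate 2 (not isolated)
Conditions: LiBH(s-Bu)3, THF, −78 °C; then PhNTf2, −78 °C to rt
Reagents that add atoms: N-phenylbis(trifluoromethanesulfonimide), O=S(=O)(N(c1ccccc1)S(=O)(=O)C(F)(F)F)C(F)(F)F
Why: Conjugate (1,4) hydride reduction of the enone gives the tetrasubstituted enolate regiospecifically, and O-triflation (enolate trapping) gives the enol triflate without touching the C7 stereocentre inherited from carvone.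

Step 2
Reactants: 3 enol triflate; 4 isopropenylboronic acid pinacol ester
Product: 5 (4R)-1-methyl-2,4-di(prop-1-en-2-yl)cyclohex-1-ene
Conditions: Pd(dppf)Cl2 (cat.), K3PO4, dioxane/H2O, 80 °C
Reagents that add atoms: none
Why: Suzuki–Miyaura cross-coupling of the enol triflate with the alkenylboronate attaches C4 with C3 and C15 and completes the C3=C4–C5=C10 diene; no stereocentre is affected.

Step 3
Reactants: 5 triene; 6 acrolein
Product: 7 1α-formyl-4,10β-dimethyl-7β-(prop-1-en-2-yl)-Δ4(5)-octalin
Conditions: (S)-3,3-diphenyl-1-(o-tolyl)tetrahydro-1H,3H-pyrrolo[1,2-c][1,3,2]oxazaborole·HNTf2 (cat.), CH2Cl2, −78 to −40 °C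
Reagents that add atoms: none
Why: A Lewis-acid-catalysed, asynchronous but suprafacial Diels–Alder [4+2] cycloaddition: the catalyst-bound acrolein is attacked at its β-carbon C2 by the unhindered CH2 terminus C3, allyl-cation character builds over C4–C5–C10, and the formyl-bearing C1 closes on C10, the only terminus that gives a six-membered ring. The closest known reaction type is the oxazaborolidinium-catalysed enantioselective Diels–Alder reaction of enals with alkyl-substituted dienes, together with cycloadditions of 2-methyl-1-vinylcyclohexenes that create an angular-methyl quaternary carbon. Ring A is closed in the [4+2] mode, both sigma bonds forming on one face of the diene and the C4=C5 alkene remaining between them. C10 is set by the diene face attacked: the chiral catalyst fixes the exposed face of acrolein and the endo transition state then selects the diene face (reagent control), the remote C7 centre makes the C10 epimer a separable diastereomer, and C1 follows the endo rule (formyl α) but is erased in step 4, so both C1 epimers converge. The step needs regioselectivity (C1 to C10), face selectivity at C10 and chemoselectivity for the diene over the isolated isopropenyl group; the first is secured by the polarisation of the tetra-alkyl diene (largest HOMO coefficient at C3), the last by conjugation, and the cisoid conformer is populated because the transoid one suffers a C14/C15 methyl–methyl clash.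

Step 4
Reactants: 7 aldehyde
Product: 9 4,10β-dimethyl-7β-(prop-1-en-2-yl)-Δ4(5)-octalin-1-one, via hydroperoxy aldehyde 8 (not isolated)
Conditions: Cu(OAc)2 (cat.), 2,2'-bipyridine, DABCO, O2 (1 atm), DMF, 40 °C
Reagents that add atoms: dioxygen, O=O
Why: Copper-catalysed aerobic oxidative deformylation of an α-branched aldehyde (enolisation, α-hydroperoxidation, loss of formic acid) turns the traceless activating group into the C1 ketone and erases the C1 stereocentre.

Step 5
Reactants: 9 ketone
Product: 11 4,10β-dimethyl-7β-(prop-1-en-2-yl)-Δ1(2),4(5)-hexalin-1-yl trifluoromethanesulfonate, via potassium enolate 10 (not isolated)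
Conditions: KN(SiMe3)2, THF, −78 °C; then PhNTf2, −78 to 0 °C
Reagents that add atoms: N-phenylbis(trifluoromethanesulfonimide), O=S(=O)(N(c1ccccc1)S(=O)(=O)C(F)(F)F)C(F)(F)F
Why: Because C10 is quaternary the ketone can enolise only towards C2, so deprotonation and O-triflation (enolate trapping) give a single enol triflate.

Step 6
Reactants: 11 enol triflate
Product: 12 1-bromo-4,10β-dimethyl-7β-(prop-1-en-2-yl)-Δ1(2),4(5)-hexalin
Conditions: Ni(OAc)2·4H2O (cat.), 1,5-cyclooctadiene, Zn (cat.), LiBr, DMA/THF, rt
Reagents that add atoms: lithium bromide, [Li+].[Br-]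
Why: Nickel-catalysed halide exchange of an enol triflate (oxidative addition to zerovalent nickel formed in situ, triflate–bromide exchange, C–Br reductive elimination) gives the cyclic alkenyl bromide, its geometry fixed by the ring.

Step 7
Reactants: 12 alkenyl bromide
Product: 14 7β-acetyl-1-bromo-4,10β-dimethyl-Δ1(2),4(5)-hexalin, via vicinal diol 13 (not isolated)
Conditions: OsO4 (cat.), NaIO4, 2,6-lutidine, dioxane/H2O, rt
Reagents that add atoms: osmium tetroxide, O=[Os](=O)(=O)=O (catalytic oxygen carrier); sodium periodate, [Na+].[O-]I(=O)(=O)=O (terminal oxidant)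
Why: Lemieux–Johnson oxidation: OsO4 dihydroxylates the unhindered 1,1-disubstituted isopropenyl alkene in preference to the tetrasubstituted C4=C5 alkene and the electron-poor bromoalkene, periodate cleaves the diol to the methyl ketone, and the β (equatorial) acetyl group at C7 is the stable epimer.

Step 8
Reactants: 14 bromo-diene methyl ketone
Product: 15 7β-acetyl-1β-bromo-4,10β-dimethyl-Δ4(5)-octalin
Conditions: Mn(dpm)3 (cat., dpm = dipivaloylmethanate), PhSiH3, t-BuOOH, i-PrOH, rt, degassed
Reagents that add atoms: none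
Why: Metal-hydride hydrogen-atom-transfer (MHAT) hydrogenation of a haloalkene: H-atom transfer to C2 gives the α-bromo radical at C1, which takes its second hydrogen on the α face, anti to the axial C10 methyl, so bromine ends β (equatorial), while the C–Br bond, the ketone and the unreactive tetrasubstituted C4=C5 alkene survive.

Step 9
Reactants: 15 methyl ketone
Product: 19 1β-bromo-7β-ethynyl-4,10β-dimethyl-Δ4(5)-octalin, via lithium enolate 16 (not isolated), via enol phosphate 17 (not isolated), via lithium acetylide 18 (not isolated)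
Conditions: LiN(i-Pr)2, THF, −78 °C; ClP(O)(OEt)2; then LiN(i-Pr)2 (excess), −78 °C to rt; aqueous work-up
Reagents that add atoms: none
Why: Enol phosphate route from a methyl ketone to a terminal alkyne (kinetic enolisation on the methyl side, O-phosphorylation, base-induced β-elimination), with C7 untouched and the equatorial bromide inert because it has no anti-periplanar hydrogen.

Step 10
Reactants: 19 alkyne
Product: 21 1β-bromo-7β-[(E)-1-iodoprop-1-en-2-yl]-4,10β-dimethyl-Δ4(5)-octalin, via alkenylalane 20 (not isolated)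
Conditions: AlMe3, Cp2ZrCl2 (cat.), H2O (substoichiometric), CH2Cl2, −20 °C; then I2, THF, −20 to 0 °C
Reagents that add atoms: trimethylaluminium, C[Al](C)C; iodine, II
Why: Zirconium-catalysed carboalumination adds methyl and aluminium syn across the terminal alkyne with aluminium on the terminal carbon, and iodinolysis with retention gives the (E)-alkenyl iodide that fixes the C11=C12 geometry.

Step 11
Reactants: 21 alkenyl iodide
Product: 23 1β-bromo-7β-[(E)-1-iodoprop-1-en-2-yl]-10β-methyl-4-methylidene-trans-decalin-5α-ol, via allylic hydroperoxide 22 (not isolated)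
Conditions: O2, visible light, tetraphenylporphyrin (cat.), CH2Cl2, 0 °C; then PPh3, 0 °C to rt
Reagents that add atoms: dioxygen, O=O
Why: Schenck ene reaction: singlet oxygen attacks the electron-rich tetrasubstituted C4=C5 alkene on the α face (anti to the axial C10 methyl), bonds to C5 and abstracts a hydrogen of the C15 methyl, so reduction of the hydroperoxide gives the 5α-hydroxy 4(15)-ene with trans ring fusion; the iodoalkene is too electron-poor to compete.

Step 12
Reactants: 24 2-methylbut-1-en-3-yne; 25 pinacolborane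
Product: 26 (E)-4,4,5,5-tetramethyl-2-(3-methylbuta-1,3-dien-1-yl)-1,3,2-dioxaborolane
Conditions: Cp2Zr(H)Cl (cat.), Et3N (cat.), neat, 60 °C
Reagents that add atoms: none
Why: Zirconium-hydride-catalysed hydroboration of the terminal alkyne (syn, anti-Markovnikov) gives the (E)-dienylboronate and leaves the 1,1-disubstituted alkene untouched.

Step 13
Reactants: 23 alkenyl iodide alcohol; 26 dienylboronate
Product: 27 CNP0385268.1, (1R,5R,7R,10R)-1β-bromo-10β-methyl-4-methylidene-7β-[(2E,4E)-6-methylhepta-2,4,6-trien-2-yl]-trans-decalin-5α-ol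
Conditions: Pd(PPh3)4 (cat.), K3PO4, THF/H2O, 40 °C
Reagents that add atoms: none
Why: Suzuki–Miyaura cross-coupling with retention of both alkene geometries joins C12 to C13; the alkenyl iodide undergoes oxidative addition far faster than the secondary alkyl bromide, and the tertiary allylic alcohol needs no protection.

## Compound list

1 | (R)-(−)-carvone | C=C(C)[C@@H]1CC=C(C)C(=O)C1 | starting material
2 | lithium (5R)-2-methyl-5-(prop-1-en-2-yl)cyclohex-1-en-1-olate | C=C(C)[C@@H]1CCC(C)=C([O-])C1.[Li+] | intermediate
3 | (5R)-2-methyl-5-(prop-1-en-2-yl)cyclohex-1-en-1-yl trifluoromethanesulfonate | C=C(C)[C@@H]1CCC(C)=C(OS(=O)(=O)C(F)(F)F)C1 | intermediate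
4 | isopropenylboronic acid pinacol ester | CC(=C)B1OC(C)(C)C(C)(C)O1 | starting material
5 | (4R)-1-methyl-2,4-di(prop-1-en-2-yl)cyclohex-1-ene | C=C(C)[C@@H]1CCC(C)=C(C(C)=C)C1 | intermediate
6 | acrolein | C=CC=O | starting material
7 | 1α-formyl-4,10β-dimethyl-7β-(prop-1-en-2-yl)-Δ4(5)-octalin | C=C(C)[C@@H]1CC[C@@]2(C)[C@@H](C=O)CCC(C)=C2C1 | intermediate
8 | 1-formyl-1-hydroperoxy-4,10β-dimethyl-7β-(prop-1-en-2-yl)-Δ4(5)-octalin | C=C(C)[C@@H]1CC[C@@]2(C)C(OO)(C=O)CCC(C)=C2C1 | intermediate
9 | 4,10β-dimethyl-7β-(prop-1-en-2-yl)-Δ4(5)-octalin-1-one | C=C(C)[C@@H]1CC[C@@]2(C)C(=O)CCC(C)=C2C1 | intermediate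
10 | potassium C1=C2 enolate of 9 | C=C(C)[C@@H]1CC[C@@]2(C)C([O-])=CCC(C)=C2C1.[K+] | intermediate
11 | 4,10β-dimethyl-7β-(prop-1-en-2-yl)-Δ1(2),4(5)-hexalin-1-yl trifluoromethanesulfonate | C=C(C)[C@@H]1CC[C@@]2(C)C(OS(=O)(=O)C(F)(F)F)=CCC(C)=C2C1 | intermediate
12 | 1-bromo-4,10β-dimethyl-7β-(prop-1-en-2-yl)-Δ1(2),4(5)-hexalin | C=C(C)[C@@H]1CC[C@@]2(C)C(Br)=CCC(C)=C2C1 | intermediate
13 | 1-bromo-7β-(1,2-dihydroxypropan-2-yl)-4,10β-dimethyl-Δ1(2),4(5)-hexalin | CC(O)(CO)[C@@H]1CC[C@@]2(C)C(Br)=CCC(C)=C2C1 | intermediate
14 | 7β-acetyl-1-bromo-4,10β-dimethyl-Δ1(2),4(5)-hexalin | CC(=O)[C@@H]1CC[C@@]2(C)C(Br)=CCC(C)=C2C1 | intermediate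
15 | 7β-acetyl-1β-bromo-4,10β-dimethyl-Δ4(5)-octalin | CC(=O)[C@@H]1CC[C@@]2(C)[C@H](Br)CCC(C)=C2C1 | intermediate
16 | lithium enolate of 15 (methyl side) | C=C([O-])[C@@H]1CC[C@@]2(C)[C@H](Br)CCC(C)=C2C1.[Li+] | intermediate
17 | diethyl enol phosphate of 15 | C=C(OP(=O)(OCC)OCC)[C@@H]1CC[C@@]2(C)[C@H](Br)CCC(C)=C2C1 | intermediate
18 | lithium acetylide of 19 | [Li+].[C-]#C[C@@H]1CC[C@@]2(C)[C@H](Br)CCC(C)=C2C1 | intermediate
19 | 1β-bromo-7β-ethynyl-4,10β-dimethyl-Δ4(5)-octalin | C#C[C@@H]1CC[C@@]2(C)[C@H](Br)CCC(C)=C2C1 | intermediate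
20 | (E)-alkenyl(dimethyl)alane from 19 | C[Al](C)/C=C(\C)[C@@H]1CC[C@@]2(C)[C@H](Br)CCC(C)=C2C1 | intermediate
21 | 1β-bromo-7β-[(E)-1-iodoprop-1-en-2-yl]-4,10β-dimethyl-Δ4(5)-octalin | I/C=C(\C)[C@@H]1CC[C@@]2(C)[C@H](Br)CCC(C)=C2C1 | intermediate
22 | 1β-bromo-5α-hydroperoxy-7β-[(E)-1-iodoprop-1-en-2-yl]-10β-methyl-4-methylidene-trans-decalin | I/C=C(\C)[C@@H]1CC[C@@]2(C)[C@H](Br)CCC(=C)[C@]2(OO)C1 | intermediate
23 | 1β-bromo-7β-[(E)-1-iodoprop-1-en-2-yl]-10β-methyl-4-methylidene-trans-decalin-5α-ol | I/C=C(\C)[C@@H]1CC[C@@]2(C)[C@H](Br)CCC(=C)[C@]2(O)C1 | intermediate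
24 | 2-methylbut-1-en-3-yne | C=C(C)C#C | starting material
25 | pinacolborane | B1OC(C)(C)C(C)(C)O1 | starting material
26 | (E)-4,4,5,5-tetramethyl-2-(3-methylbuta-1,3-dien-1-yl)-1,3,2-dioxaborolane | CC(=C)/C=C/B1OC(C)(C)C(C)(C)O1 | intermediate
27 | CNP0385268.1 | C=C(C)/C=C/C=C(\C)[C@@H]1CC[C@@]2(C)[C@H](Br)CCC(=C)[C@]2(O)C1 | target

## Step count and risks

Total step count: 13. Longest linear sequence: 12 steps (steps 1 to 11 and 13); step 12 is a one-step side branch.

Steps most likely to fail:

1. Step 3 (Diels–Alder). Bond formation at the fully substituted C10 terminus may be slow, the strong Lewis acid may oligomerise the triene, and the catalyst may fail to override the ring's own facial preference at C10. Fallback: triene 5 is reacted without catalyst with nitroethylene (benzene, rt), the smallest and most reactive ketene-equivalent dienophile, to give the nitro cycloadduct F1 with the same orientation. The C10 epimers, diastereomers because C7 is fixed, are separated by chromatography. A Nef reaction (NaOMe, MeOH; then buffered aqueous TiCl3) converts F1 into ketone 9, where the main route continues.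

2. Step 11 (ene reaction). Hydrogen abstraction from the ring methylenes C3 or C6 instead of the C15 methyl, or oxygen attack on the β face, would give regio- or stereoisomeric hydroperoxides. Fallback: alkenyl iodide 21 is epoxidised with mCPBA (NaHCO3, CH2Cl2, 0 °C) on the α face to the 4α,5α-epoxide F2. This is isomerised with diethylaluminium 2,2,6,6-tetramethylpiperidide (from lithium 2,2,6,6-tetramethylpiperidide and Et2AlCl, toluene, 0 °C), which removes a proton from the least hindered C15 methyl syn to the oxygen and gives allylic alcohol 23.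

3. Step 8 (MHAT hydrogenation). Reductive loss of bromine, slow hydrogen-atom transfer to the hindered alkenyl bromide, or delivery of the second hydrogen on the β face would cost the C1 bromide or its configuration. Fallback: ketone 9 is condensed with hydrazine to hydrazone F3 and oxidised with CuBr2 and LiOt-Bu to the geminal dibromide F4. One equivalent of Bu3SnH (AIBN, benzene, 80 °C) removes one bromine through the same α-bromo radical and, by hydrogen delivery on the α face, should give the 1β-bromide F5. Lemieux–Johnson cleavage of its isopropenyl group (OsO4 cat., NaIO4) then gives methyl ketone 15.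

## Further compounds

F1 | step 3 | 1α-nitro-4,10β-dimethyl-7β-(prop-1-en-2-yl)-Δ4(5)-octalin | C=C(C)[C@@H]1CC[C@@]2(C)[C@@H]([N+](=O)[O-])CCC(C)=C2C1
F2 | step 11 | 1β-bromo-4α,5α-epoxy-7β-[(E)-1-iodoprop-1-en-2-yl]-4,10β-dimethyl-trans-decalin | I/C=C(\C)[C@@H]1CC[C@@]2(C)[C@H](Br)CC[C@@]3(C)O[C@]32C1
F3 | step 8 | hydrazone of ketone 9 | C=C(C)[C@@H]1CC[C@@]2(C)C(=NN)CCC(C)=C2C1
F4 | step 8 | 1,1-dibromo-4,10β-dimethyl-7β-(prop-1-en-2-yl)-Δ4(5)-octalin | C=C(C)[C@@H]1CC[C@@]2(C)C(Br)(Br)CCC(C)=C2C1
F5 | step 8 | 1β-bromo-4,10β-dimethyl-7β-(prop-1-en-2-yl)-Δ4(5)-octalin | C=C(C)[C@@H]1CC[C@@]2(C)[C@H](Br)CCC(C)=C2C1
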